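**Retrosynthetic overview**
- The strategy rests on the single bond between C6 of ring A (the carbon lying between the C5 and C7 hydroxyl-bearing carbons) and the allylic CH2 (C1'') of the (E)-4-hydroxy-3-methylbut-2-enyl chain.
- Cutting this bond gives two electrophiles: a 6-iodo genistein bis(silyl ether), iodinated ortho to the free chelated C5 hydroxyl, and an (E)-allylic acetate carrying the CH2OH as a silyl ether. A nickel/zinc reductive cross-coupling joins them.
- Rings A, B and C are all bought together in genistein; no ring is formed anywhere in the route.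
- The E olefin is set by SeO2 oxidation of prenyl acetate and carried through the coupling; global desilylation finishes the synthesis.

Key step: step 5

Remark on the chemistry (assumption): the target SMILES places CH2OH trans to the benzylic CH2 across C2''=C3'' (E), and the route is built for that isomer; genistein and prenyl acetate are taken as the purchased carbon skeletons.

**Step 1**
Reactants: 1 genistein
Product: 2 7,4'-bis-O-TBS genistein
Conditions: TBSCl (2.2 equiv), imidazole (4 equiv), DMF, 0 °C to rt
Reagents that add atoms: tert-butyldimethylsilyl chloride, CC(C)(C)[Si](C)(C)Cl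
Why: Imidazole-mediated phenol silylation, in which the C5 hydroxyl is held in a hydrogen bond to the C4 carbonyl and is hindered, so about two equivalents of silyl chloride should cap only the C7 and C4' phenols.

**Step 2**
Reactants: 2 7,4'-bis-O-TBS genistein
Product: 3 6-iodo-7,4'-bis-O-TBS genistein (fragment 1)
Conditions: BnNMe3·ICl2 (1.05 equiv), CaCO3, CH2Cl2–MeOH, rt, dark
Reagents that add atoms: benzyltrimethylammonium dichloroiodate, C[N+](C)(C)Cc1ccccc1.Cl[I-]Cl
Why: Electrophilic aromatic iodination directed by the free C5 phenol to its ortho carbon C6, the site this reagent is known to select on 5-hydroxy-7-alkoxychromones (not C8), with CaCO3 taking up the HCl so that the aryl silyl ethers should remain.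

**Step 3**
Reactants: 4 prenyl acetate
Product: 6 (E)-4-hydroxy-3-methylbut-2-en-1-yl acetate, via (E)-4-acetoxy-2-methylbut-2-enal 5 (not isolated)
Conditions: SeO2 (cat.), t-BuOOH, salicylic acid (cat.), CH2Cl2, rt; then crude mixture, NaBH4, MeOH, 0 °C
Reagents that add atoms: selenium dioxide, O=[Se]=O (oxygen carrier); tert-butyl hydroperoxide, CC(C)(C)OO (terminal oxygen source)
Why: Catalytic SeO2/t-BuOOH allylic oxidation (ene reaction, then [2,3]-sigmatropic shift) attacks the methyl group trans to the acetoxymethyl chain on the more substituted olefin carbon, which fixes the E geometry, and the brief borohydride treatment returns the over-oxidised enal 5 to alcohol 6 without cleaving the acetate.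

**Step 4**
Reactants: 6 (E)-4-hydroxy-3-methylbut-2-en-1-yl acetate
Product: 7 (E)-4-(tert-butyldimethylsilyloxy)-3-methylbut-2-en-1-yl acetate (fragment 2)
Conditions: TBSCl (1.2 equiv), imidazole (2 equiv), CH2Cl2, 0 °C to rt
Reagents that add atoms: tert-butyldimethylsilyl chloride, CC(C)(C)[Si](C)(C)Cl
Why: Standard silylation of a primary alcohol under neutral conditions that leave the allylic acetate and the olefin geometry untouched.

**Step 5**
Reactants: 3 6-iodo-7,4'-bis-O-TBS genistein (fragment 1); 7 (E)-4-(tert-butyldimethylsilyloxy)-3-methylbut-2-en-1-yl acetate (fragment 2, 1.5–2 equiv)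
Product: 8 6-[(E)-4-(tert-butyldimethylsilyloxy)-3-methylbut-2-en-1-yl]-7,4'-bis-O-TBS genistein
Conditions: NiBr2(1,2-dimethoxyethane) (10 mol %), 4,4'-di-tert-butyl-2,2'-bipyridine (12 mol %), Zn powder (3 equiv), N,N-dimethylacetamide, 40 °C, argon
Reagents that add atoms: none
Why: Zinc reduces the divalent nickel salt to a zerovalent nickel–bipyridine complex that inserts into the C6–I bond of 3; after one-electron reduction by zinc the arylnickel ionises the acetate of 7 to an η3-allylnickel unit, and the aryl(allyl)nickel species reductively eliminates at the unsubstituted CH2 terminus to form C6–C1'' while zinc turns the catalyst over. The closest known reaction type is the nickel-catalysed, zinc-driven reductive cross-electrophile allylation of aryl halides with allylic acetates, which gives linear allylarenes; here it is applied to an aryl iodide flanked by two oxygen substituents and to a trisubstituted allyl partner, a combination that remains to be tested. No ring is closed and no stereocentre is created. The step needs site selectivity on ring A, fixed by the position of the iodine (C6, not C8 or oxygen), and linear selectivity with retention of the E olefin, which follows from bond formation at the less hindered allyl terminus and from the fact that scrambling would require nickel to σ-bond at the fully substituted carbon. Because both partners are electrophiles, no basic aryl-metal reagent has to coexist with the chelated C5 phenol or the chromone carbonyl, and the allylic silyl ether is too poor a leaving group to compete with the acetate.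

**Step 6**
Reactants: 8 6-[(E)-4-(tert-butyldimethylsilyloxy)-3-methylbut-2-en-1-yl]-7,4'-bis-O-TBS genistein
Product: 9 5,7-dihydroxy-6-[(E)-4-hydroxy-3-methylbut-2-en-1-yl]-3-(4-hydroxyphenyl)-4H-chromen-4-one (target)
Conditions: TBAF (4 equiv), AcOH (4 equiv), THF, 0 °C to rt
Reagents that add atoms: none
Why: Fluoride-mediated cleavage of the two aryl and one primary alkyl Si–O bonds, buffered with acetic acid so the liberated phenoxides are protonated at once, under conditions to which the olefin, the allylic alcohol and the chromone are inert.

**Compound list**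
1 | genistein, 5,7-dihydroxy-3-(4-hydroxyphenyl)-4H-chromen-4-one | O=c1c(-c2ccc(O)cc2)coc2cc(O)cc(O)c12 | starting material
2 | 7,4'-bis-O-TBS genistein, 7-(tert-butyldimethylsilyloxy)-3-[4-(tert-butyldimethylsilyloxy)phenyl]-5-hydroxy-4H-chromen-4-one | CC(C)(C)[Si](C)(C)Oc1ccc(-c2coc3cc(O[Si](C)(C)C(C)(C)C)cc(O)c3c2=O)cc1 | intermediate
3 | 6-iodo-7,4'-bis-O-TBS genistein (fragment 1) | CC(C)(C)[Si](C)(C)Oc1ccc(-c2coc3cc(O[Si](C)(C)C(C)(C)C)c(I)c(O)c3c2=O)cc1 | intermediate
4 | prenyl acetate, 3-methylbut-2-en-1-yl acetate | CC(=O)OCC=C(C)C | starting material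
5 | (E)-4-acetoxy-2-methylbut-2-enal | CC(=O)OC/C=C(\C)C=O | intermediate
6 | (E)-4-hydroxy-3-methylbut-2-en-1-yl acetate | CC(=O)OC/C=C(\C)CO | intermediate
7 | (E)-4-(tert-butyldimethylsilyloxy)-3-methylbut-2-en-1-yl acetate (fragment 2) | CC(=O)OC/C=C(\C)CO[Si](C)(C)C(C)(C)C | intermediate
8 | 6-[(E)-4-(tert-butyldimethylsilyloxy)-3-methylbut-2-en-1-yl]-7,4'-bis-O-TBS genistein | C/C(=C\Cc1c(O[Si](C)(C)C(C)(C)C)cc2occ(-c3ccc(O[Si](C)(C)C(C)(C)C)cc3)c(=O)c2c1O)CO[Si](C)(C)C(C)(C)C | intermediate
9 | 5,7-dihydroxy-6-[(E)-4-hydroxy-3-methylbut-2-en-1-yl]-3-(4-hydroxyphenyl)-4H-chromen-4-one (EANPDB LEGU_00416) | C/C(=C\Cc1c(O)cc2occ(-c3ccc(O)cc3)c(=O)c2c1O)CO | target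

**Step count**
Total steps: 6. Longest linear sequence: 4 steps (steps 1, 2, 5, 6; the fragment 2 branch, steps 3, 4, 5, 6, is equally long).

**Steps most likely to fail**

1. Step 5 (reductive cross-coupling).
   - What may go wrong: oxidative addition at the doubly flanked C6–I bond may be slow, so that reduction of C–I to C–H and self-coupling of the allyl partner outrun the cross-coupling. The allylnickel may also isomerise (loss of E geometry or attack at the substituted terminus) or lose its silyloxy group by reductive 1,4-elimination.
   - Fallback (known chemistry), setting out from iodide 3 and coming back at target 9. Stille coupling of 3 with allyltributylstannane (Pd(PPh3)4, a zerovalent palladium catalyst, toluene, 100 °C) should give 6-allyl-7,4'-bis-O-TBS genistein F1. Olefin cross-metathesis of F1 with excess methacrolein (second-generation Hoveyda–Grubbs catalyst, CH2Cl2, 40 °C) should give the thermodynamically favoured (E)-enal, 6-[(E)-3-methyl-4-oxobut-2-en-1-yl]-7,4'-bis-O-TBS genistein F2. Luche reduction (NaBH4, CeCl3·7H2O, MeOH–THF, −40 °C), in which the aldehyde is reduced far faster than the vinylogous-ester chromone, should give 6-[(E)-4-hydroxy-3-methylbut-2-en-1-yl]-7,4'-bis-O-TBS genistein F3. Desilylation of F3 under the conditions of step 6 then gives 9.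

2. Step 2 (iodination).
   - What may go wrong: iodination at C8 or twice on ring A, and methanolysis of the labile C7 aryl silyl ether in the methanolic medium. The site of iodination should be confirmed before the material is carried on.
   - Fallback, setting out from genistein 1 and coming back at iodide 3. Acetal protection (MOMCl, i-Pr2NEt, CH2Cl2) should give 7,4'-bis-O-MOM genistein F4, whose ethers are stable in methanol. Iodination with BnNMe3·ICl2/CaCO3 in CH2Cl2–MeOH should give 6-iodo-7,4'-bis-O-MOM genistein F5. Acid methanolysis (HCl, MeOH, rt to 40 °C) should give 6-iodogenistein F6. Bis-silylation of F6 with TBSCl/imidazole as in step 1 then gives 3.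

3. Step 3 (allylic oxidation).
   - What may go wrong: incomplete conversion alongside over-oxidation, loss of the small volatile products on work-up, and partial acetate cleavage or migration during the reduction.
   - Fallback, setting out from prenyl acetate 4 and coming back at alcohol 6. Ozonolysis of 4 (O3, CH2Cl2, −78 °C; then Me2S) should give 2-oxoethyl acetate F7. Wittig olefination of F7 with the formyl-stabilised ylide 2-(triphenylphosphoranylidene)propanal (toluene, 80 °C) should give E-enal 5, this time isolated. Reduction with NaBH4 (MeOH, 0 °C) then gives 6.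

**Further compounds**
F1 | step 5 | 6-allyl-7,4'-bis-O-TBS genistein | C=CCc1c(O[Si](C)(C)C(C)(C)C)cc2occ(-c3ccc(O[Si](C)(C)C(C)(C)C)cc3)c(=O)c2c1O
F2 | step 5 | 6-[(E)-3-methyl-4-oxobut-2-en-1-yl]-7,4'-bis-O-TBS genistein | C/C(=C\Cc1c(O[Si](C)(C)C(C)(C)C)cc2occ(-c3ccc(O[Si](C)(C)C(C)(C)C)cc3)c(=O)c2c1O)C=O
F3 | step 5 | 6-[(E)-4-hydroxy-3-methylbut-2-en-1-yl]-7,4'-bis-O-TBS genistein | C/C(=C\Cc1c(O[Si](C)(C)C(C)(C)C)cc2occ(-c3ccc(O[Si](C)(C)C(C)(C)C)cc3)c(=O)c2c1O)CO
F4 | step 2 | 7,4'-bis-O-MOM genistein | COCOc1ccc(-c2coc3cc(OCOC)cc(O)c3c2=O)cc1
F5 | step 2 | 6-iodo-7,4'-bis-O-MOM genistein | COCOc1ccc(-c2coc3cc(OCOC)c(I)c(O)c3c2=O)cc1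
F6 | step 2 | 6-iodogenistein | O=c1c(-c2ccc(O)cc2)coc2cc(O)c(I)c(O)c12
F7 | step 3 | 2-oxoethyl acetate | CC(=O)OCC=O
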